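**Retrosynthetic overview**
1. Target 26 ⇒ acetonide removal and allylic CH3→CHO oxidation of lactone 24. The γ-lactone is the last ring formed, by oxidative lactonisation of the 6-OH/12-OH diol 22.
2. The 8-O-acyl bond ⇒ alcohol 16 + acid 19. Acid 19 comes from (S)-glyceraldehyde acetonide by alkyne homologation and branched hydroxycarbonylation. During acylation 6-OH is masked as C–Bpin and 12-OH as its silyl ether.
3. The C6/C7/C8 triad ⇒ 2-alkenyl enone 14 (β-borylation, axial protonation, single-electron ketone reduction) ⇒ Negishi coupling of iodoenone 9 ⇒ ketone 7.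
4. Key disconnection: cyclohexanone 7 with its C10 quaternary centre ⇒ one-carbon radical ring expansion with vinylation of siloxybicyclo[3.1.0]hexane 5 and vinyl bromide.
5. 5 ⇒ cyclopropanation of silyl enol ether 4 ⇒ asymmetric conjugate addition to 2-methylcyclopentenone. Ring order: cyclopentane → bicyclo[3.1.0]hexane → cyclohexane → γ-lactone.

Notation and assumption: ring positions use elemane numbering. C10 is the quaternary carbon (Me, vinyl), C9 the ring CH2, C8 the acyloxy carbon, C7 (bonded to C11) and C6 (bonded to O) the lactone fusion carbons, and C5 the carbon bearing the C4 propenal unit. α is the face of 6-O and 8-O; β is the face of 10-Me. Compounds 2 and 6 (solutions) and 17 are taken as commercial.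

**Step 1**
Reactants: 1 2-methylcyclopent-2-en-1-one; 2 isopropenylmagnesium bromide
Product: 4 (S)-trimethyl{[2-methyl-3-(prop-1-en-2-yl)cyclopent-1-en-1-yl]oxy}silane, via bromomagnesium enolate 3 (not isolated)
Conditions: CuBr·SMe2 (5 mol %), TADDOL-derived chiral phosphine–phosphite ligand (6 mol %), 2-MeTHF, −78 °C; then TMSCl, Et3N, DMPU, −78 → 0 °C
Reagents that add atoms: chlorotrimethylsilane, C[Si](C)(C)Cl
Why: Copper(I)-catalysed asymmetric conjugate addition of the Grignard reagent sets C5 under catalyst control (ligand enantiomer chosen for the S product), and O-silylation of the regiodefined enolate fixes the tetrasubstituted C8=C10 enol ether.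

**Step 2**
Reactants: 4 (S)-silyl enol ether
Product: 5 (4S)-5-methyl-4-(prop-1-en-2-yl)-1-(trimethylsilyloxy)bicyclo[3.1.0]hexane (cyclopropane CH2 anti to the isopropenyl group)
Conditions: Et2Zn (1.3 equiv), CH2I2 (1.3 equiv), CH2Cl2, 0 °C
Reagents that add atoms: diiodomethane, ICI
Why: Furukawa–Simmons–Smith cyclopropanation is fastest at the electron-rich silyl enol ether and occurs anti to the isopropenyl group, and the two new bridgehead centres are erased again in step 3.

**Step 3**
Reactants: 5 siloxybicyclo[3.1.0]hexane; 6 vinyl bromide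
Product: 7 (3S,4S)-3-ethenyl-3-methyl-4-(prop-1-en-2-yl)cyclohexan-1-one
Conditions: 3CzClIPN (2 mol %), Ni(TMHD)2 (10 mol %), K2HPO4 (2 equiv), H2O (5 equiv), 6 (3 equiv, 1 M in THF), DMA, 450 nm LEDs, 25 °C
Reagents that add atoms: none
Why: Proposed new method: the excited cyanoarene (E* about +1.56 V) oxidises the strained, electron-rich siloxycyclopropane, the radical cation loses Me3Si+ to water/phosphate and cleaves the internal C8–C10 bond (tertiary rather than primary radical) to give the ring-expanded 3-oxocyclohexyl radical, this radical is captured by vinyl–Ni(II)Br (from oxidative addition of 6 to Ni(0)) on the face anti to the adjacent isopropenyl group, reductive elimination from Ni(III) forms the C10–vinyl bond and the quaternary stereocentre, and the photocatalyst radical anion (−1.16 V) returns Ni(I) to Ni(0); the closest known reaction types are the FeCl3-mediated ring expansion of siloxycyclopropanes, the Dowd–Beckwith 1,2-acyl-shift ring expansion and the diketonate-nickel/photoredox coupling of tertiary radicals with sp2 bromides, which have not been merged, used with a vinyl halide or used to set a ring stereocentre.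

**Step 4**
Reactants: 7 ketone
Product: 8 (4S,5S)-5-ethenyl-5-methyl-4-(prop-1-en-2-yl)cyclohex-2-en-1-one
Conditions: IBX (1.8 equiv), DMSO/fluorobenzene, 70 °C
Reagents that add atoms: none
Why: IBX dehydrogenation of the ketone can only introduce the C6=C7 double bond because C10 is quaternary, and the isolated alkenes are inert.

**Step 5**
Reactants: 8 enone
Product: 9 (4S,5S)-5-ethenyl-2-iodo-5-methyl-4-(prop-1-en-2-yl)cyclohex-2-en-1-one
Conditions: I2 (1.5 equiv), pyridine/CH2Cl2 (1:1), 0 °C → rt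
Reagents that add atoms: iodine, II
Why: Baylis–Hillman-type α-iodination (pyridine conjugate addition, enolate iodination, elimination) functionalises only the enone α-carbon C7.

**Step 6**
Reactants: 10 2-bromoprop-2-en-1-ol
Product: 11 [(2-bromoprop-2-en-1-yl)oxy](tert-butyl)dimethylsilane
Conditions: TBSCl, imidazole, CH2Cl2, rt
Reagents that add atoms: tert-butyldimethylsilyl chloride, CC(C)(C)[Si](C)(C)Cl
Why: Standard silyl protection of the primary allylic alcohol, which will become C12–O.

**Step 7**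
Reactants: 9 iodoenone; 11 bromoallyl silyl ether
Product: 14 (4S,5S)-2-[3-(tert-butyldimethylsilyloxy)prop-1-en-2-yl]-5-ethenyl-5-methyl-4-(prop-1-en-2-yl)cyclohex-2-en-1-one, via alkenyllithium 12 (not isolated), via alkenylzinc chloride 13 (not isolated)
Conditions: 11, t-BuLi (2 equiv), Et2O, −78 °C; ZnCl2, THF, → 0 °C; then 9, Pd(PPh3)4 (5 mol %), THF, rt
Reagents that add atoms: none
Why: Bromine–lithium exchange, transmetalation to zinc and Negishi cross-coupling form the C7–C11 bond at the C(sp2)–I site, and the alkenylzinc halide does not add to the enone.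

**Step 8**
Reactants: 14 2-alkenyl enone
Product: 15 (2R,3R,4S,5S)-2-[3-(tert-butyldimethylsilyloxy)prop-1-en-2-yl]-5-ethenyl-5-methyl-4-(prop-1-en-2-yl)-3-(4,4,5,5-tetramethyl-1,3,2-dioxaborolan-2-yl)cyclohexan-1-one
Conditions: B2pin2 (1.2 equiv), CuCl (5 mol %), DPEphos (5 mol %), NaOt-Bu (10 mol %), MeOH (2 equiv), THF, rt
Reagents that add atoms: bis(pinacolato)diboron, CC1(C)OB(OC1(C)C)B1OC(C)(C)C(C)(C)O1
Why: Copper(I)-catalysed conjugate borylation delivers boron to C6 anti to the C5 isopropenyl group (6α-B), the epimerisable C7 settles equatorial on protonation (trans to both neighbours), and the non-activated alkenes do not react.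

**Step 9**
Reactants: 15 β-boryl ketone
Product: 16 (1S,2R,3R,4S,5S)-2-[3-(tert-butyldimethylsilyloxy)prop-1-en-2-yl]-5-ethenyl-5-methyl-4-(prop-1-en-2-yl)-3-(4,4,5,5-tetramethyl-1,3,2-dioxaborolan-2-yl)cyclohexan-1-ol
Conditions: SmI2 (2.5 equiv), H2O, Et3N, THF, 0 °C, 5 min
Reagents that add atoms: none
Why: Single-electron (ketyl/organosamarium) reduction gives the thermodynamically preferred equatorial 8α-alcohol, whereas hydride reagents would attack the α face away from the axial 10-methyl group and give the axial epimer, and the isolated alkenes, the C–B bond and the silyl ether are not reduced.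

**Step 10**
Reactants: 17 (S)-2,2-dimethyl-1,3-dioxolane-4-carbaldehyde
Product: 18 (R)-4-ethynyl-2,2-dimethyl-1,3-dioxolane
Conditions: dimethyl (1-diazo-2-oxopropyl)phosphonate, K2CO3, MeOH, 0 °C → rt
Reagents that add atoms: dimethyl (1-diazo-2-oxopropyl)phosphonate, COP(=O)(OC)C(=[N+]=[N-])C(C)=O
Why: Ohira–Bestmann (Seyferth–Gilbert) homologation turns the aldehyde into the terminal alkyne without touching the stereocentre, whose descriptor changes only through CIP priorities.

**Step 11**
Reactants: 18 alkyne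
Product: 19 2-[(4R)-2,2-dimethyl-1,3-dioxolan-4-yl]prop-2-enoic acid
Conditions: Pd(OAc)2 (0.5 mol %), 2-(diphenylphosphino)pyridine (5 mol %), MsOH (5 mol %), CO (20 bar), H2O (5 equiv), THF, 50 °C
Reagents that add atoms: carbon monoxide, [C-]#[O+]; water, O
Why: Palladium/2-pyridylphosphine-catalysed Reppe-type hydroxycarbonylation of a terminal alkyne is strongly Markovnikov-selective and gives the 2-substituted acrylic acid directly.

**Step 12**
Reactants: 16 8α-alcohol; 19 acid
Product: 20 (1S,2R,3R,4S,5S)-2-[3-(tert-butyldimethylsilyloxy)prop-1-en-2-yl]-5-ethenyl-5-methyl-4-(prop-1-en-2-yl)-3-(4,4,5,5-tetramethyl-1,3,2-dioxaborolan-2-yl)cyclohexyl 2-[(4R)-2,2-dimethyl-1,3-dioxolan-4-yl]prop-2-enoate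
Conditions: DIC (1.5 equiv), DMAP (0.3 equiv), CH2Cl2, 0 °C → rt
Reagents that add atoms: none
Why: Steglich esterification is unambiguous because 8-OH is the only free hydroxyl.

**Step 13**
Reactants: 20 boronate ester
Product: 21 (1S,2S,3R,4S,5S)-2-[3-(tert-butyldimethylsilyloxy)prop-1-en-2-yl]-5-ethenyl-3-hydroxy-5-methyl-4-(prop-1-en-2-yl)cyclohexyl 2-[(4R)-2,2-dimethyl-1,3-dioxolan-4-yl]prop-2-enoate
Conditions: NaBO3·4H2O (4 equiv), THF/H2O (1:1), rt
Reagents that add atoms: sodium perborate, O[B-]1(O)OO[B-](O)(O)OO1.[Na+].[Na+]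
Why: Perborate oxidation of the C–B bond proceeds by boron-to-oxygen 1,2-migration with retention and reveals the equatorial 6α-OH under conditions mild enough for the acrylate ester.

**Step 14**
Reactants: 21 silyl ether
Product: 22 (1S,2S,3R,4S,5S)-5-ethenyl-3-hydroxy-2-(3-hydroxyprop-1-en-2-yl)-5-methyl-4-(prop-1-en-2-yl)cyclohexyl 2-[(4R)-2,2-dimethyl-1,3-dioxolan-4-yl]prop-2-enoate
Conditions: HF·pyridine, pyridine, THF, 0 °C → rt
Reagents that add atoms: none
Why: Buffered fluoride desilylation frees the primary allylic 12-OH while the acetonide and the ester stay intact.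

**Step 15**
Reactants: 22 diol
Product: 24 (3aR,4S,6S,7S,7aR)-6-ethenyl-6-methyl-3-methylidene-2-oxo-7-(prop-1-en-2-yl)octahydro-1-benzofuran-4-yl 2-[(4R)-2,2-dimethyl-1,3-dioxolan-4-yl]prop-2-enoate, via lactol 23 (not isolated)
Conditions: TEMPO (20 mol %), PhI(OAc)2 (2.5 equiv), CH2Cl2, rt
Reagents that add atoms: none
Why: TEMPO/PhI(OAc)2 oxidative lactonisation oxidises only the primary allylic alcohol, the enal is trapped by the trans-vicinal 6α-OH as a lactol, and the lactol is oxidised to the trans-fused α-methylene-γ-butyrolactone.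

**Step 16**
Reactants: 24 lactone
Product: 25 (3aR,4S,6S,7R,7aR)-6-ethenyl-6-methyl-3-methylidene-2-oxo-7-(3-oxoprop-1-en-2-yl)octahydro-1-benzofuran-4-yl 2-[(4R)-2,2-dimethyl-1,3-dioxolan-4-yl]prop-2-enoate
Conditions: SeO2 (1.5 equiv), 1,4-dioxane, 70 °C
Reagents that add atoms: selenium dioxide, O=[Se]=O
Why: Riley allylic oxidation attacks the only electron-rich alkene that carries an allylic CH3 (the vinyl group has no allylic hydrogen and the two acrylate-type alkenes are electron-poor) and takes C15 to the enal.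

**Step 17**
Reactants: 25 acetonide
Product: 26 (3aR,4S,6S,7R,7aR)-6-ethenyl-6-methyl-3-methylidene-2-oxo-7-(3-oxoprop-1-en-2-yl)octahydro-1-benzofuran-4-yl (3R)-3,4-dihydroxy-2-methylidenebutanoate (CNP0204284.1)
Conditions: AcOH/H2O (4:1), 40 °C
Reagents that add atoms: none
Why: Mild acid hydrolysis of the isopropylidene acetal releases the (R)-diol without affecting the enal, the lactone, the ester or any stereocentre.

**Compound list**
1 | 2-methylcyclopent-2-en-1-one | CC1=CCCC1=O | starting material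
2 | isopropenylmagnesium bromide | CC(=C)[Mg]Br | starting material
3 | bromomagnesium enolate of (S)-2-methyl-3-isopropenylcyclopentanone | CC1=C(O[Mg]Br)CC[C@H]1C(C)=C | intermediate
4 | (S)-trimethyl{[2-methyl-3-(prop-1-en-2-yl)cyclopent-1-en-1-yl]oxy}silane | CC1=C(O[Si](C)(C)C)CC[C@H]1C(C)=C | intermediate
5 | (4S)-5-methyl-4-(prop-1-en-2-yl)-1-(trimethylsilyloxy)bicyclo[3.1.0]hexane, CH2 anti to isopropenyl | C[Si](C)(C)O[C@@]12CC[C@@H](C(C)=C)[C@]1(C)C2 | intermediate
6 | vinyl bromide | C=CBr | starting material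
7 | (3S,4S)-3-ethenyl-3-methyl-4-(prop-1-en-2-yl)cyclohexan-1-one | O=C1C[C@@](C)(C=C)[C@H](C(C)=C)CC1 | intermediate
8 | (4S,5S)-5-ethenyl-5-methyl-4-(prop-1-en-2-yl)cyclohex-2-en-1-one | O=C1C[C@@](C)(C=C)[C@H](C(C)=C)C=C1 | intermediate
9 | (4S,5S)-5-ethenyl-2-iodo-5-methyl-4-(prop-1-en-2-yl)cyclohex-2-en-1-one | O=C1C[C@@](C)(C=C)[C@H](C(C)=C)C=C1I | intermediate
10 | 2-bromoprop-2-en-1-ol | C=C(Br)CO | starting material
11 | [(2-bromoprop-2-en-1-yl)oxy](tert-butyl)dimethylsilane | C=C(Br)CO[Si](C)(C)C(C)(C)C | intermediate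
12 | [3-(tert-butyldimethylsilyloxy)prop-1-en-2-yl]lithium | [Li]C(=C)CO[Si](C)(C)C(C)(C)C | intermediate
13 | [3-(tert-butyldimethylsilyloxy)prop-1-en-2-yl]zinc chloride | Cl[Zn]C(=C)CO[Si](C)(C)C(C)(C)C | intermediate
14 | (4S,5S)-2-[3-(tert-butyldimethylsilyloxy)prop-1-en-2-yl]-5-ethenyl-5-methyl-4-(prop-1-en-2-yl)cyclohex-2-en-1-one | O=C1C[C@@](C)(C=C)[C@H](C(C)=C)C=C1C(=C)CO[Si](C)(C)C(C)(C)C | intermediate
15 | (2R,3R,4S,5S)-β-boryl ketone (6α-Bpin, 7β-alkenyl) | O=C1C[C@@](C)(C=C)[C@H](C(C)=C)[C@@H](B2OC(C)(C)C(C)(C)O2)[C@@H]1C(=C)CO[Si](C)(C)C(C)(C)C | intermediate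
16 | (1S,2R,3R,4S,5S)-8α-alcohol (6α-Bpin, 7β-alkenyl) | O[C@H]1C[C@@](C)(C=C)[C@H](C(C)=C)[C@@H](B2OC(C)(C)C(C)(C)O2)[C@@H]1C(=C)CO[Si](C)(C)C(C)(C)C | intermediate
17 | (S)-2,2-dimethyl-1,3-dioxolane-4-carbaldehyde | O=C[C@@H]1COC(C)(C)O1 | starting material
18 | (R)-4-ethynyl-2,2-dimethyl-1,3-dioxolane | C#C[C@@H]1COC(C)(C)O1 | intermediate
19 | 2-[(4R)-2,2-dimethyl-1,3-dioxolan-4-yl]prop-2-enoic acid | OC(=O)C(=C)[C@@H]1COC(C)(C)O1 | intermediate
20 | 8α-ester with 6α-Bpin and 12-OTBS | C=C[C@]1(C)C[C@H](OC(=O)C(=C)[C@@H]2COC(C)(C)O2)[C@@H](C(=C)CO[Si](C)(C)C(C)(C)C)[C@H](B3OC(C)(C)C(C)(C)O3)[C@H]1C(C)=C | intermediate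
21 | 8α-ester with 6α-OH and 12-OTBS | C=C[C@]1(C)C[C@H](OC(=O)C(=C)[C@@H]2COC(C)(C)O2)[C@@H](C(=C)CO[Si](C)(C)C(C)(C)C)[C@H](O)[C@H]1C(C)=C | intermediate
22 | 8α-ester 6α,12-diol | C=C[C@]1(C)C[C@H](OC(=O)C(=C)[C@@H]2COC(C)(C)O2)[C@@H](C(=C)CO)[C@H](O)[C@H]1C(C)=C | intermediate
23 | 6,12-lactol (C12 epimers) | C=C[C@]1(C)C[C@H](OC(=O)C(=C)[C@@H]3COC(C)(C)O3)[C@H]2C(=C)C(O)O[C@@H]2[C@H]1C(C)=C | intermediate
24 | trans-fused α-methylene lactone with C5 isopropenyl and side-chain acetonide | C=C[C@]1(C)C[C@H](OC(=O)C(=C)[C@@H]3COC(C)(C)O3)[C@H]2C(=C)C(=O)O[C@@H]2[C@H]1C(C)=C | intermediate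
25 | 15-al lactone with side-chain acetonide | C=C[C@]1(C)C[C@H](OC(=O)C(=C)[C@@H]3COC(C)(C)O3)[C@H]2C(=C)C(=O)O[C@@H]2[C@H]1C(=C)C=O | intermediate
26 | CNP0204284.1 | C=C[C@]1(C)C[C@H](OC(=O)C(=C)[C@@H](O)CO)[C@H]2C(=C)C(=O)O[C@@H]2[C@H]1C(=C)C=O | target

**Total step count:** 17. **Longest linear sequence:** 14 (steps 1–5, 7–9, 12–17).

**Three steps most likely to fail**

Step 3 (the proposed ring expansion with vinylation). Capture of the tertiary radical by nickel may lose to hydrogen-atom loss or to opening of the external cyclopropane bond. The fallback uses known chemistry, sets out from 5 and returns at 7. Compound 5 is treated with FeCl3 (2.2 equiv) in DMF at 0 °C. This oxidative ring expansion cleaves the same internal bond and ends in chlorine capture, giving (4S)-3-chloro-3-methyl-4-(prop-1-en-2-yl)cyclohexan-1-one F1. HCl is eliminated with NaOAc in refluxing MeOH to give (4S)-3-methyl-4-(prop-1-en-2-yl)cyclohex-2-en-1-one F2. Vinylmagnesium bromide with CuBr·SMe2 (THF, −40 °C) is then added in conjugate fashion, anti to the isopropenyl group, to give 7.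

Step 9 (C8 configuration). The reduction may not reach the equatorial alcohol cleanly, or C7 may isomerise beforehand. The fallback sets out from 15 and returns at 20. The ketone is reduced kinetically with L-Selectride (THF, −78 °C), which attacks the open α face and gives the axial 8β-alcohol F5. This alcohol is esterified with inversion by a Mitsunobu reaction with acid 19 (PPh3, DIAD, toluene, 0 °C → rt), giving 20 directly.

Step 8 (conjugate borylation of a hindered α-substituted dienone). The addition may be slow, or the C7 alkenyl group may move into conjugation. The fallback sets out from 14 and returns at 21. Nucleophilic epoxidation (t-BuOOH, DBU, CH2Cl2, 0 °C) occurs on the α face and gives the 6α,7α-epoxy ketone F3. Excess SmI2/H2O/Et3N opens the epoxide at C7 and reduces the ketone in one flask to the 6α,8α-diol F4. Acid 19 (1.0 equiv, DIC, DMAP, −20 °C) then acylates the less hindered 8-OH, because 6-OH is flanked by two branched carbons, and gives 21.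

**Further compounds**
F1 | step 3 | (4S)-3-chloro-3-methyl-4-(prop-1-en-2-yl)cyclohexan-1-one | O=C1CC(C)(Cl)[C@H](C(C)=C)CC1
F2 | step 3 | (4S)-3-methyl-4-(prop-1-en-2-yl)cyclohex-2-en-1-one | O=C1C=C(C)[C@H](C(C)=C)CC1
F3 | step 8 | 6α,7α-epoxy ketone derived from 14 | O=C1C[C@@](C)(C=C)[C@H](C(C)=C)[C@H]2O[C@@]12C(=C)CO[Si](C)(C)C(C)(C)C
F4 | step 8 | 6α,8α-diol with 7β-[3-(tert-butyldimethylsilyloxy)prop-1-en-2-yl] group | O[C@H]1C[C@@](C)(C=C)[C@H](C(C)=C)[C@@H](O)[C@@H]1C(=C)CO[Si](C)(C)C(C)(C)C
F5 | step 9 | axial 8β-alcohol (C8 epimer of 16) | O[C@@H]1C[C@@](C)(C=C)[C@H](C(C)=C)[C@@H](B2OC(C)(C)C(C)(C)O2)[C@@H]1C(=C)CO[Si](C)(C)C(C)(C)C
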